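## Analysis of the target

Target 21 is a 2,3-dihydro-1-benzofuran with a fully substituted benzene ring: C3a and C7a carry the dihydrofuran, C4 and C6 hydroxyl groups, C5 an acetyl group, and C7 a methylene bridge to C3 of a 6-ethyl-4-hydroxy-5-methyl-2H-pyran-2-one. The only stereocentre is C2 (R), which bears H, the ring oxygen O1, the C3 methylene and a 6-methylhepta-1,5-dien-2-yl group, so absolute control at this one carbon is the whole stereochemical problem. C2 is allylic and is also the alkyl carbon of an aryl ether; once the 1,1-disubstituted alkene is present, the C2–O1 bond can ionise under strong acid or with zerovalent palladium, and any carbonyl precursor of that alkene makes H-2 enolisable. Other sensitive groups are the trisubstituted alkene (acid, electrophiles), the acyl-chelated phenols (oxidation, easy C- and O-alkylation), the acidic 4-hydroxypyranone, and the methylene bridge, which is formed by reversible Mannich/Michael chemistry and can scramble to symmetrical dimers. The synthesis is hard for three reasons: six different substituents must be placed on one benzene ring with regiocontrol, C2 must be made as one enantiomer and kept so, and two nucleophilic hydroxy(hetero)arenes must be joined through one carbon cross-selectively. The plan rests on the fact that O1 on C7a is para to the C5 acetyl group and flanked by C3a and C7. Removing C3a–C3 and C7a–O1 leaves the mirror-symmetric para-iodoacetophenone 4, whose two ortho C–H bonds are equivalent (one becomes C3a, the other stays as C7–H for the bridge). The atoms C3, C2 and O1 map onto the terminal epoxide 10, whose stereocentre is not touched.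

## Retrosynthetic reasoning

**C7–CH2 bridge (21 to 14 and 18).** The bond between C7 and the bridge carbon is cut last, together with the bond from that carbon to C3 of the pyranone. C7 is the only unsubstituted ring carbon of 14, so the regiochemistry is fixed, and the acidic, polar pyranone is kept out of all earlier steps. In the forward direction 18 is aminomethylated to 19, which loses amine to the Michael acceptor 20; this is captured by C7 of 14.

**Pyranone (18 to 17 to 15 and 16).** The lactone C–O bond of 18 is opened to the 3,5-dioxo ester 17. Cutting 17 between C4 and C5 gives the γ-carbanion of 15 and the acyl donor 16. This gives the heterocycle in two steps from bulk chemicals and off the main line.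

**Functional-group changes at C2 and on the phenols (14 to 13 to 12 to 11).** The phenols are released from MOM ethers just before bridging. The C=CH2 bond of 13 is traced to the ketone 12 by a non-basic methylenation, because a vinyl epoxide cannot be carried through palladium catalysis. The ketone is stored in 11 as an open-chain dimethyl ketal and not as a cyclic one. A ketal next to the aryloxy-bearing C2 is deactivated toward hydrolysis, and only the acyclic ketal should still open under acid weak enough to keep the aryl MOM ethers and leave H-2 alone. The MOM ethers are wanted during methylenation because they keep the C5 acetyl hindered and unchelated.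

**Key disconnection (11 to 4 and 10).** C3a–C3 and C7a–O1 are cut together. Both bonds from the dihydrofuran to the arene go in one operation, the arene partner becomes symmetric, and the stereocentre arrives ready-made in 10. The forward reaction is a Catellani-type annulation with a strained bicyclic alkene as transient mediator. It has to alkylate exactly one of the two ortho C–H bonds of 4 with the CH2 terminus of 10 and then bond the freed alkoxide to the ipso carbon.

**Aryl iodide (4 to 2 to 1, through 3).** The C–I bond is traced to the C4–H bond of 2, the only ring C–H without an ortho substituent. A sterically governed C–H borylation to 3 followed by iodide-for-boron exchange reaches 4 in one pot. Electrophilic iodination would attack the oxygen-activated C3 position instead. Compound 2 is the bis-MOM ether of 1. This avoids differentiating three hydroxyl groups, which a trioxygenated acetophenone precursor would require.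

**Epoxide (10 to 9 to 6 and 8, 6 to 5, 8 from 7).** The ketal is taken back to the epoxy ketone 9. The C–C bond between the carbonyl and the chain is cut to the Weinreb amide 6 and the Grignard reagent 8, made from 7. Amide 6 comes from the chiral-pool salt 5. No bond to the stereocentre is formed or broken in these steps.

## Alternatives that were turned down

**Alternative 1:** The pyranone ring is cut at C3–C4 and O1–C2, which leads to the C7-propargylic siloxyalkyne A2 (core phenols as acetates) and the acylketene A4, released by heating the dioxinone A3.
- **Forward key step:** A formal [4+2] addition in which the ketene carbon of A4 bonds to the alkyne carbon carrying the arylmethyl group and the acyl oxygen bonds to the siloxy carbon. This gives the 2-silyloxy-4H-pyran-4-one A1; desilylation and acetate removal would finish 21.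
- **For:** The C7–CH2–pyranone connectivity exists before the heterocycle, so symmetrical methylene-bis dimers cannot form. On this point it is stronger than step 12 of the chosen route. The ring also forms under neutral thermal conditions with a substitution pattern set by the polarity of both partners.
- **Against:** A2 is a hydrolytically fragile ynol silyl ether that must be built on a benzylic carbon of the finished, stereodefined core (carboxymethylation at C7, ester-to-ynolate homologation, silylation). Both phenols must be capped because free hydroxyls trap acylketenes. The allylic aryl ether and the diene must survive about 110 °C. The disconnection also says nothing about C2 or the dihydrofuran.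
- **Comparison:** It spends four or five linear steps on the valuable core to make a ring that the chosen route prepares in two steps (18) and attaches in one. The chosen route accepts some homodimer risk in return and also solves the stereocentre.

**Alternative 2:** C3a–C3 and the bond from C2 to the dienyl carbon are cut together, which leads to the aryl iodide A6 and the lithium pinacol borate A7 bearing a vinyl and a 6-methylhepta-1,5-dien-2-yl group.
- **Forward key step:** Enantioselective conjunctive cross-coupling with Pd(OAc)2 and a chiral bisphosphine. The aryl-palladium unit adds to the vinyl terminus of A7 while the dienyl group migrates from boron to the neighbouring carbon. This gives the (S)-allylic boronate A5 with C3a–C3, the C2–alkenyl bond and the C2 stereocentre. Oxidation with retention to the (S)-alcohol A8, desilylation and an invertive Mitsunobu closure of the C7a phenol onto C2 would complete the ring.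
- **For:** The stereocentre comes from a catalyst, either enantiomer is accessible, and the 1,1-disubstituted alkene is installed directly. No ketal, C2 ketone or methylenation is needed. Here it is stronger than the chosen route, which uses steps 5, 7 and 8 for the alkene and passes through an enolisable ketone.
- **Against:** A6 is flanked by oxygen substituents on both sides, which is unfavourable for a step that needs alkene binding at a crowded aryl-palladium centre. Alkenyl groups migrate reluctantly and can transfer directly (Suzuki–Miyaura), and the catalyst must choose the vinyl over the dienyl ligand of A7. The ring is not closed in the key step, and the later substitution at a secondary allylic carbinol can leak through SN2′ or ionisation and erode the ee.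
- **Comparison:** The chosen route makes the same C3a–C3 bond, closes the ring in the same operation, and takes C2 from the chiral pool by a mechanism that does not touch it. The price is the ketone detour.

**Alternative 3:** The pyranone is cut at C4–C5 and O1–C2. C2, C3 and the bridge carbon are stored in a dihydrocoumarin spanning the C6 oxygen and C7, so the precursors are the acid chloride A10 and pentan-3-one A11.
- **Forward key step:** Loss of HCl from A10 gives the acylketene A12, which C-acylates the enol of A11. The enol oxygen of the resulting diketone then attacks the lactone carbonyl, so the pyranone closes as the C6 phenol is released. This gives the C4 acetate A9, which is deacetylated to 21.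
- **For:** The bridge again precedes the heterocycle, the lactone doubles as protection of the C6 hydroxyl, and the second component is a bulk ketone. In economy of the last bond formations it is the most elegant of the four.
- **Against:** Acylketenes react with ketones mainly at the carbonyl group (dioxinone formation) or at enol oxygen, and A11 has little enol, so C-acylation is the least likely pathway. The acid chloride must be made on a substrate with an acid-sensitive diene and an allylic aryl ether. A10 needs C7 functionalisation, malonate condensation, reduction and differentiation of the C4 and C6 hydroxyls. C2 is left unsolved.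
- **Comparison:** It has more linear steps on the chiral core and a key step with unfavourable chemoselectivity, against a two-step synthesis of 18 and a one-step union in the chosen route.

Key step: step 6

Assumption: compounds 1, 5, 7, 15 and 16 and all catalyst components, including the bridgehead-substituted norbornene, are taken as purchasable; the choice of 1-alkylnorbornene is open.

## Route

Step 1
Reactants: 1 1-(2,6-dihydroxyphenyl)ethanone
Product: 2 1-[2,6-bis(methoxymethoxy)phenyl]ethanone
Conditions: NaH (2.5 equiv), MOMCl (2.5 equiv), DMF, 0 °C → rt
Reagents that add atoms: chloromethyl methyl ether, COCCl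
Why: Double Williamson etherification of the bis-phenoxide; NaH also deprotonates the hydroxyl that is hydrogen-bonded to the acetyl group, and the hindered ketone is left alone at this temperature.

Step 2
Reactants: 2 1-[2,6-bis(methoxymethoxy)phenyl]ethanone
Product: 4 1-[4-iodo-2,6-bis(methoxymethoxy)phenyl]ethanone, via aryl pinacol boronate 3 (not isolated)
Conditions: [Ir(OMe)(cod)]2 (1.5 mol%), 4,4′-di-tert-butyl-2,2′-bipyridine (3 mol%), B2pin2 (1.0 equiv), THF, 80 °C; evaporate; CuI (10 mol%), 1,10-phenanthroline (20 mol%), KI (1.5 equiv), MeOH/H2O, air, 80 °C
Reagents that add atoms: potassium iodide, [K+].[I-]; bis(pinacolato)diboron, CC1(C)OB(OC1(C)C)B1OC(C)(C)C(C)(C)O1 (boryl group of intermediate 3 only)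
Why: Iridium-catalysed C–H borylation is governed by sterics and C4–H of 2 is the only ring C–H without an ortho substituent, so boron should enter para to the acetyl group; CuI-mediated iododeboronation then exchanges boron for iodine at that carbon, whereas electrophilic iodination would attack the oxygen-activated C3 position.

Step 3
Reactants: 5 potassium (2R)-oxirane-2-carboxylate
Product: 6 (2R)-N-methoxy-N-methyloxirane-2-carboxamide
Conditions: MeNH(OMe)·HCl (1.1 equiv), EDC·HCl (1.2 equiv), HOBt (10 mol%), CH2Cl2/DMF, 0 °C → rt
Reagents that add atoms: N,O-dimethylhydroxylamine hydrochloride, CNOC.Cl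
Why: Carbodiimide amide coupling of the carboxylic acid freed by the amine hydrochloride, under near-neutral conditions; no bond to the stereocentre is made or broken and no strong base or Lewis acid is present, so the epoxide and its R configuration should persist.

Step 4
Reactants: 6 (2R)-N-methoxy-N-methyloxirane-2-carboxamide; 7 5-bromo-2-methylpent-2-ene
Product: 9 5-methyl-1-[(2R)-oxiran-2-yl]hex-4-en-1-one, via homoprenylmagnesium bromide 8 (not isolated)
Conditions: 7, Mg, THF, rt → 40 °C; then 6, THF, −78 → −20 °C; aq. NH4Cl
Reagents that add atoms: magnesium, [Mg] (in intermediate 8 only)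
Why: Weinreb ketone synthesis; the Grignard reagent 8 adds to the amide faster than to the terminal epoxide at low temperature, and the magnesium chelate of the tetrahedral adduct prevents a second addition until the cold quench, with the stereocentre as a spectator.

Step 5
Reactants: 9 5-methyl-1-[(2R)-oxiran-2-yl]hex-4-en-1-one
Product: 10 (2R)-2-(1,1-dimethoxy-5-methylhex-4-en-1-yl)oxirane
Conditions: MeOSiMe3 (3 equiv), Me3SiOTf (5 mol%), CH2Cl2, −78 °C; pyridine quench
Reagents that add atoms: methoxytrimethylsilane, CO[Si](C)(C)C
Why: Silyl-triflate-catalysed ketalisation with an alkoxysilane (Noyori-type), driven by formation of the disiloxane under aprotic conditions at −78 °C, where an epoxide deactivated by the neighbouring carbonyl should stay closed; the trisubstituted alkene cannot trap the oxocarbenium ion productively (four-membered ring or secondary cation).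

Step 6
Reactants: 4 1-[4-iodo-2,6-bis(methoxymethoxy)phenyl]ethanone; 10 (2R)-2-(1,1-dimethoxy-5-methylhex-4-en-1-yl)oxirane
Product: 11 1-[(2R)-2-(1,1-dimethoxy-5-methylhex-4-en-1-yl)-4,6-bis(methoxymethoxy)-2,3-dihydro-1-benzofuran-5-yl]ethanone
Conditions: Pd(OAc)2 (10 mol%), 2-dicyclohexylphosphino-2′,6′-diisopropoxybiphenyl (20 mol%), 1-methylbicyclo[2.2.1]hept-2-ene (1 equiv), Cs2CO3 (1.5 equiv), 10 (1.5 equiv), 1,4-dioxane, 100 °C
Reagents that add atoms: none
Why: Catellani annulation of an aryl iodide with an epoxide, the closest known reaction type being the palladium/norbornene ortho-alkylation/ipso-etherification that gives 2-substituted 2,3-dihydrobenzofurans. Zerovalent palladium inserts into the C–I bond of 4, the norbornene adds across the aryl–palladium bond, and carbonate-assisted palladation of the adjacent C–H gives a five-membered aryl–norbornyl palladacycle of divalent palladium. The palladacycle is alkylated by the epoxide at its CH2 terminus (SN2-type opening to tetravalent palladium, possibly through the iodohydrin alkoxide), and reductive elimination forms C3a–C3. The bridgehead methyl group then forces β-carbon elimination of the norbornene after this single ortho functionalisation, which limits the reaction to one of the two equivalent ortho C–H bonds. The resulting aryl-palladium alkoxide is a six-membered oxapalladacycle, and C–O reductive elimination at the ipso carbon closes the five-membered dihydrofuran (C7a–O1) and returns zerovalent palladium. No new stereocentre is formed and neither bond to the epoxide CH is broken, so the R configuration of 10 becomes C2 of 11. Attack at CH2 is secured by the quaternary ketal carbon on the other epoxide carbon, and the para acetyl group makes the aryl ligand electron-poor, which favours C–O reductive elimination over β-hydride loss from the alkoxide. The MOM ethers are the smallest base-stable phenol protection, which matters because the C–H to be palladated is flanked by one of them.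

Step 7
Reactants: 11 1-[(2R)-2-(1,1-dimethoxy-5-methylhex-4-en-1-yl)-4,6-bis(methoxymethoxy)-2,3-dihydro-1-benzofuran-5-yl]ethanone
Product: 12 1-[(2R)-5-acetyl-4,6-bis(methoxymethoxy)-2,3-dihydro-1-benzofuran-2-yl]-5-methylhex-4-en-1-one
Conditions: PPTS (20 mol%), acetone/H2O (10:1), 40 °C
Reagents that add atoms: water, O
Why: Acid-catalysed hydrolysis of an open-chain dimethyl ketal through its oxocarbenium ion; the acyclic ketal is expected to open under pyridinium-level acidity although the α-aryloxy group retards ionisation, while the aryl MOM ethers survive and H-2 is not enolised.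

Step 8
Reactants: 12 1-[(2R)-5-acetyl-4,6-bis(methoxymethoxy)-2,3-dihydro-1-benzofuran-2-yl]-5-methylhex-4-en-1-one
Product: 13 1-[(2R)-4,6-bis(methoxymethoxy)-2-(6-methylhepta-1,5-dien-2-yl)-2,3-dihydro-1-benzofuran-5-yl]ethanone
Conditions: Zn, CH2Br2, TiCl4, THF, −40 → 5 °C (reagent aged); then 12, CH2Cl2, 0 °C → rt
Reagents that add atoms: dibromomethane, BrCBr
Why: Lombardo methylenation; the non-basic titanium–zinc methylene reagent converts enolisable ketones into 1,1-disubstituted alkenes without epimerising the α-centre, and the C5 acetyl group, twisted out of conjugation and shielded by two ortho MOM ethers, should react much more slowly than the aliphatic ketone.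

Step 9
Reactants: 13 1-[(2R)-4,6-bis(methoxymethoxy)-2-(6-methylhepta-1,5-dien-2-yl)-2,3-dihydro-1-benzofuran-5-yl]ethanone
Product: 14 1-[(2R)-4,6-dihydroxy-2-(6-methylhepta-1,5-dien-2-yl)-2,3-dihydro-1-benzofuran-5-yl]ethanone
Conditions: 3 M aq. HCl, MeOH, rt
Reagents that add atoms: none
Why: Acid-catalysed cleavage of aryl MOM ethers by acetal transfer to methanol; MOM ethers ortho to a carbonyl group are among the most labile, so dilute acid at room temperature should suffice and leave both alkenes and the allylic C2–O1 bond intact.

Step 10
Reactants: 15 methyl 3-oxopentanoate; 16 N-methoxy-N-methylpropanamide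
Product: 17 methyl 4-methyl-3,5-dioxoheptanoate
Conditions: 15 (2 equiv), LiN(iPr)2 (4 equiv), THF, −78 → 0 °C; then 16 (1 equiv), −78 °C → rt; 1 M HCl
Reagents that add atoms: none
Why: γ-Acylation of a β-keto ester dianion; the more basic γ-carbanion attacks the Weinreb amide, whose chelated adduct prevents double addition, and the second equivalent of dianion takes up the acidic proton of the product (17 is racemic at C4 and largely enolised, which is of no consequence).

Step 11
Reactants: 17 methyl 4-methyl-3,5-dioxoheptanoate
Product: 18 6-ethyl-4-hydroxy-5-methyl-2H-pyran-2-one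
Conditions: DBU (1.5 equiv), toluene, reflux; 1 M HCl
Reagents that add atoms: none
Why: Base-promoted lactonisation of a 3,5-dioxo ester; the C5 enolate oxygen attacks the ester carbonyl in a six-membered closure and loss of methoxide gives the aromatic 4-hydroxy-2-pyranone.

Step 12
Reactants: 14 1-[(2R)-4,6-dihydroxy-2-(6-methylhepta-1,5-dien-2-yl)-2,3-dihydro-1-benzofuran-5-yl]ethanone; 18 6-ethyl-4-hydroxy-5-methyl-2H-pyran-2-one
Product: 21 3-{[(2R)-5-acetyl-4,6-dihydroxy-2-(6-methylhepta-1,5-dien-2-yl)-2,3-dihydro-1-benzofuran-7-yl]methyl}-6-ethyl-4-hydroxy-5-methyl-2H-pyran-2-one, via pyranone Mannich base 19 (not isolated), via methylidene pyrandione 20 (not isolated)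
Conditions: 18 (1.5 equiv), [Me2N=CH2]I (1.5 equiv), NaOAc (1.5 equiv), MeCN, rt; then 14 (1 equiv), 60 °C
Reagents that add atoms: N,N-dimethylmethylideneammonium iodide, C=[N+](C)C.[I-]
Why: Mannich aminomethylation of 18 at C3 gives 19, which loses dimethylamine (retro-Michael) to the methylidene dione 20; conjugate addition of 14 through C7, its only unsubstituted ring carbon, and re-aromatisation give the bridge, a known way to methylene-bridged acylphloroglucinol–pyranone dimers, and C2 is not involved.

## Compound list

1 | 1-(2,6-dihydroxyphenyl)ethanone | CC(=O)c1c(O)cccc1O | starting material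
2 | 1-[2,6-bis(methoxymethoxy)phenyl]ethanone | CC(=O)c1c(OCOC)cccc1OCOC | intermediate
3 | 1-[2,6-bis(methoxymethoxy)-4-(4,4,5,5-tetramethyl-1,3,2-dioxaborolan-2-yl)phenyl]ethanone | CC(=O)c1c(OCOC)cc(cc1OCOC)B1OC(C)(C)C(C)(C)O1 | intermediate (not isolated)
4 | 1-[4-iodo-2,6-bis(methoxymethoxy)phenyl]ethanone | CC(=O)c1c(OCOC)cc(I)cc1OCOC | intermediate
5 | potassium (2R)-oxirane-2-carboxylate | [K+].[O-]C(=O)[C@H]1CO1 | starting material
6 | (2R)-N-methoxy-N-methyloxirane-2-carboxamide | CON(C)C(=O)[C@H]1CO1 | intermediate
7 | 5-bromo-2-methylpent-2-ene | CC(C)=CCCBr | starting material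
8 | (4-methylpent-3-en-1-yl)magnesium bromide | CC(C)=CCC[Mg]Br | intermediate (not isolated)
9 | 5-methyl-1-[(2R)-oxiran-2-yl]hex-4-en-1-one | CC(C)=CCCC(=O)[C@H]1CO1 | intermediate
10 | (2R)-2-(1,1-dimethoxy-5-methylhex-4-en-1-yl)oxirane | CC(C)=CCCC(OC)(OC)[C@H]1CO1 | intermediate
11 | 1-[(2R)-2-(1,1-dimethoxy-5-methylhex-4-en-1-yl)-4,6-bis(methoxymethoxy)-2,3-dihydro-1-benzofuran-5-yl]ethanone | CC(C)=CCCC(OC)(OC)[C@H]1Cc2c(OCOC)c(C(C)=O)c(OCOC)cc2O1 | intermediate
12 | 1-[(2R)-5-acetyl-4,6-bis(methoxymethoxy)-2,3-dihydro-1-benzofuran-2-yl]-5-methylhex-4-en-1-one | CC(C)=CCCC(=O)[C@H]1Cc2c(OCOC)c(C(C)=O)c(OCOC)cc2O1 | intermediate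
13 | 1-[(2R)-4,6-bis(methoxymethoxy)-2-(6-methylhepta-1,5-dien-2-yl)-2,3-dihydro-1-benzofuran-5-yl]ethanone | C=C(CCC=C(C)C)[C@H]1Cc2c(OCOC)c(C(C)=O)c(OCOC)cc2O1 | intermediate
14 | 1-[(2R)-4,6-dihydroxy-2-(6-methylhepta-1,5-dien-2-yl)-2,3-dihydro-1-benzofuran-5-yl]ethanone | C=C(CCC=C(C)C)[C@H]1Cc2c(O)c(C(C)=O)c(O)cc2O1 | intermediate
15 | methyl 3-oxopentanoate | CCC(=O)CC(=O)OC | starting material
16 | N-methoxy-N-methylpropanamide | CCC(=O)N(C)OC | starting material
17 | methyl 4-methyl-3,5-dioxoheptanoate | CCC(=O)C(C)C(=O)CC(=O)OC | intermediate
18 | 6-ethyl-4-hydroxy-5-methyl-2H-pyran-2-one | CCc1oc(=O)cc(O)c1C | intermediate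
19 | 3-[(dimethylamino)methyl]-6-ethyl-4-hydroxy-5-methyl-2H-pyran-2-one | CCc1oc(=O)c(CN(C)C)c(O)c1C | intermediate (not isolated)
20 | 6-ethyl-5-methyl-3-methylidene-2H-pyran-2,4(3H)-dione | CCC1=C(C)C(=O)C(=C)C(=O)O1 | intermediate (not isolated)
21 | 3-{[(2R)-5-acetyl-4,6-dihydroxy-2-(6-methylhepta-1,5-dien-2-yl)-2,3-dihydro-1-benzofuran-7-yl]methyl}-6-ethyl-4-hydroxy-5-methyl-2H-pyran-2-one | C=C(CCC=C(C)C)[C@H]1Cc2c(O)c(C(C)=O)c(O)c(Cc3c(O)c(C)c(CC)oc3=O)c2O1 | target

## Step count and least certain steps

Total: 12 steps. Longest linear sequence: 8 steps (steps 3, 4, 5, 6, 7, 8, 9 and 12, from 5 to 21). The arene branch (steps 1 and 2) and the pyranone branch (steps 10 and 11) are shorter.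

**Step 6 (key step).** The most likely failure is slow ortho C–H palladation. Each ortho C–H of 4 is flanked by a MOM ether and the bridgehead-substituted norbornene adds further bulk, so the aryl–norbornyl palladium species may end in reduction or cyclobutene formation before it reaches the palladacycle. A second risk is β-hydride loss from the palladium alkoxide in place of C–O reductive elimination.
Fallback: it sets out from boronate 3 (step 2 stopped after the borylation stage) and returns at 13. Compound 3 is oxidised with NaBO3·4H2O in THF/H2O to 1-[4-hydroxy-2,6-bis(methoxymethoxy)phenyl]ethanone F1, and one equivalent of N-iodosuccinimide gives 1-[4-hydroxy-3-iodo-2,6-bis(methoxymethoxy)phenyl]ethanone F2. F2 is annulated with 7-methyl-3-methylideneocta-1,6-diene (C=CC(=C)CCC=C(C)C) under Pd(OAc)2, a chiral phosphine and NaHCO3 in a Larock-type heteroannulation of an ortho-iodophenol with a 1,3-diene. The aryl-palladium unit adds to the monosubstituted vinyl terminus and the phenoxide attacks the allyl-palladium intermediate at the adjacent carbon. This leads directly to 13 and bypasses steps 5 to 8; C2 is then set by the chiral ligand and no longer by 5.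

**Step 5.** The epoxide may be opened by the silyl triflate (or by addition of the methoxysilane) faster than the carbonyl is ketalised, because the carbonyl is deactivated by the adjacent epoxide.
Fallback: it sets out from 9 and returns at 10. The epoxide is opened at CH2 with LiBr/AcOH in THF to (2S)-1-bromo-2-hydroxy-7-methyloct-6-en-3-one F3 (the descriptor changes only through priorities). The ketone is ketalised with trimethyl orthoformate and camphorsulfonic acid in MeOH to (2S)-1-bromo-3,3-dimethoxy-7-methyloct-6-en-2-ol F4. K2CO3 in MeOH then recloses the epoxide, with the C–O bond at the stereocentre never broken, to give 10.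

**Step 8.** Chemoselectivity between the two ketones may be incomplete (methylenation of the C5 acetyl group as well). The titanium and zinc halides may also cause partial MOM loss or enolisation at C2, with erosion of ee.
Fallback: it sets out from 12 and returns at 13 by a Peterson olefination. Me3SiCH2MgCl with CeCl3 in THF at −78 °C (non-basic organocerium addition to the less hindered ketone) gives 1-[(2R)-2-[2-hydroxy-6-methyl-1-(trimethylsilyl)hept-5-en-2-yl]-4,6-bis(methoxymethoxy)-2,3-dihydro-1-benzofuran-5-yl]ethanone F5 as a mixture of carbinol epimers. KH in THF then eliminates silanolate to give 13.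

**Step 9.** Acid may add to the trisubstituted or 1,1-disubstituted alkene, or ionise the allylic C2–O1 bond, before both MOM ethers are gone.
Fallback: it sets out from 12 and returns at 14 by changing the order of events. The MOM ethers are removed at the ketone stage with ZnBr2 and propane-1-thiol in CH2Cl2 at 0 °C to give 1-[(2R)-5-acetyl-4,6-dihydroxy-2,3-dihydro-1-benzofuran-2-yl]-5-methylhex-4-en-1-one F6. An excess of the Zn/CH2Br2/TiCl4 reagent then methylenates the aliphatic ketone, the acetyl group being protected as its metal-chelated phenoxide, to give 14.

**Step 12.** The bridge may scramble. Retro-Mannich release of 18 from 19 allows 20 to be captured by 18 and not by 14, which gives the symmetrical methylene-bis(pyranone) and lowers conversion of the valuable partner.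
Fallback: it sets out from 14 and returns at 21 with the roles reversed. Compound 14 is aminomethylated at C7 with [Me2N=CH2]I to 1-[(2R)-7-[(dimethylamino)methyl]-4,6-dihydroxy-2-(6-methylhepta-1,5-dien-2-yl)-2,3-dihydro-1-benzofuran-5-yl]ethanone F7. F7 is then heated with an excess of 18 in MeCN, so that the ortho-quinone methide from F7 is trapped by C3 of the pyranone to give 21.

## Further compounds

F1 | step 6 | 1-[4-hydroxy-2,6-bis(methoxymethoxy)phenyl]ethanone | CC(=O)c1c(OCOC)cc(O)cc1OCOC
F2 | step 6 | 1-[4-hydroxy-3-iodo-2,6-bis(methoxymethoxy)phenyl]ethanone | CC(=O)c1c(OCOC)cc(O)c(I)c1OCOC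
F3 | step 5 | (2S)-1-bromo-2-hydroxy-7-methyloct-6-en-3-one | CC(C)=CCCC(=O)[C@H](O)CBr
F4 | step 5 | (2S)-1-bromo-3,3-dimethoxy-7-methyloct-6-en-2-ol | CC(C)=CCCC(OC)(OC)[C@H](O)CBr
F5 | step 8 | 1-[(2R)-2-[2-hydroxy-6-methyl-1-(trimethylsilyl)hept-5-en-2-yl]-4,6-bis(methoxymethoxy)-2,3-dihydro-1-benzofuran-5-yl]ethanone (carbinol epimers) | CC(C)=CCCC(O)(C[Si](C)(C)C)[C@H]1Cc2c(OCOC)c(C(C)=O)c(OCOC)cc2O1
F6 | step 9 | 1-[(2R)-5-acetyl-4,6-dihydroxy-2,3-dihydro-1-benzofuran-2-yl]-5-methylhex-4-en-1-one | CC(C)=CCCC(=O)[C@H]1Cc2c(O)c(C(C)=O)c(O)cc2O1
F7 | step 12 | 1-[(2R)-7-[(dimethylamino)methyl]-4,6-dihydroxy-2-(6-methylhepta-1,5-dien-2-yl)-2,3-dihydro-1-benzofuran-5-yl]ethanone | C=C(CCC=C(C)C)[C@H]1Cc2c(O)c(C(C)=O)c(O)c(CN(C)C)c2O1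
A1 | alternative 1 | (2R)-5-acetyl-7-{[6-ethyl-5-methyl-4-oxo-2-(triisopropylsilyloxy)-4H-pyran-3-yl]methyl}-2-(6-methylhepta-1,5-dien-2-yl)-2,3-dihydro-1-benzofuran-4,6-diyl diacetate | C=C(CCC=C(C)C)[C@H]1Cc2c(OC(C)=O)c(C(C)=O)c(OC(C)=O)c(Cc3c(O[Si](C(C)C)(C(C)C)C(C)C)oc(CC)c(C)c3=O)c2O1
A2 | alternative 1 | (2R)-5-acetyl-2-(6-methylhepta-1,5-dien-2-yl)-7-[3-(triisopropylsilyloxy)prop-2-yn-1-yl]-2,3-dihydro-1-benzofuran-4,6-diyl diacetate | C=C(CCC=C(C)C)[C@H]1Cc2c(OC(C)=O)c(C(C)=O)c(OC(C)=O)c(CC#CO[Si](C(C)C)(C(C)C)C(C)C)c2O1
A3 | alternative 1 | 6-ethyl-2,2,5-trimethyl-4H-1,3-dioxin-4-one | CCC1=C(C)C(=O)OC(C)(C)O1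
A4 | alternative 1 | 2-methyl-3-oxopent-1-en-1-one (acylketene) | CCC(=O)C(C)=C=O
A5 | alternative 2 | 1-[4-(tert-butyldimethylsilyloxy)-2,6-bis(methoxymethoxy)-3-[(2S)-7-methyl-3-methylidene-2-(4,4,5,5-tetramethyl-1,3,2-dioxaborolan-2-yl)oct-6-en-1-yl]phenyl]ethanone | C=C(CCC=C(C)C)[C@@H](B1OC(C)(C)C(C)(C)O1)Cc1c(O[Si](C)(C)C(C)(C)C)cc(OCOC)c(C(C)=O)c1OCOC
A6 | alternative 2 | 1-[4-(tert-butyldimethylsilyloxy)-3-iodo-2,6-bis(methoxymethoxy)phenyl]ethanone | CC(=O)c1c(OCOC)cc(O[Si](C)(C)C(C)(C)C)c(I)c1OCOC
A7 | alternative 2 | lithium ethenyl(6-methylhepta-1,5-dien-2-yl)(pinacolato)borate | [Li+].C=C[B-]1(OC(C)(C)C(C)(C)O1)C(=C)CCC=C(C)C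
A8 | alternative 2 | 1-[4-(tert-butyldimethylsilyloxy)-3-[(2S)-2-hydroxy-7-methyl-3-methylideneoct-6-en-1-yl]-2,6-bis(methoxymethoxy)phenyl]ethanone | C=C(CCC=C(C)C)[C@@H](O)Cc1c(O[Si](C)(C)C(C)(C)C)cc(OCOC)c(C(C)=O)c1OCOC
A9 | alternative 3 | (2R)-5-acetyl-7-[(6-ethyl-4-hydroxy-5-methyl-2-oxo-2H-pyran-3-yl)methyl]-6-hydroxy-2-(6-methylhepta-1,5-dien-2-yl)-2,3-dihydro-1-benzofuran-4-yl acetate | C=C(CCC=C(C)C)[C@H]1Cc2c(OC(C)=O)c(C(C)=O)c(O)c(Cc3c(O)c(C)c(CC)oc3=O)c2O1
A10 | alternative 3 | acid chloride of the 3,4-dihydrocoumarin-3-carboxylic acid formed across the C6 oxygen and C7 of the C4-acetylated (2R)-dihydrobenzofuran core | C=C(CCC=C(C)C)[C@H]1Cc2c(OC(C)=O)c(C(C)=O)c3OC(=O)C(C(Cl)=O)Cc3c2O1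
A11 | alternative 3 | pentan-3-one | CCC(=O)CC
A12 | alternative 3 | acylketene derived from A10 by loss of HCl (3-(oxomethylidene)dihydrocoumarin on the same core) | C=C(CCC=C(C)C)[C@H]1Cc2c(OC(C)=O)c(C(C)=O)c3OC(=O)C(=C=O)Cc3c2O1
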